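The route cuts the Z-alkene C3=C4 by metathesis inside a temporary ring. The C2 hydroxyl and the formyl carbon of ring B flank this alkene. C2, its oxygen, the formyl carbon, two ring B carbons, C4 and C3 can therefore form a seven-membered cyclic acetal. Step 11 forges C3=C4, makes Z the only possible geometry, and keeps the aldehyde and C2–OH masked, so the ring A ester stays on C1. Its precursor is the mixed methyl acetal between a 2-vinyl ring B aldehyde (MOM and TBS ethers) and the C2–OH of a syn (S,S) vinyl diol esterified at C1 with 5-bromo-2-methylbenzoic acid. Desilylation, Ullmann closure of the 12-membered ring and acid hydrolysis follow.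

Key step: step 11

Locants:
- C1 is the carbinol carbon bearing pentyl and the ester oxygen.
- C2 is the neighbouring carbinol carbon (free OH in the target).
- C3=C4 is the alkene, with C4 on ring B.
- Ring A is the methyl-substituted benzoate ring; ring B is the formyl-phenol ring.

Remark (configuration): the target SMILES reads S at C1 and S at C2 (a syn diol), with a Z-alkene in a 12-membered ring. The S,S series requires the borane made from (+)-Ipc2BOMe, which derives from (−)-α-pinene.

Remark (design): the ring B phenol that later forms the diaryl ether is kept as a TBS ether through acetal exchange and metathesis. A free ortho-hydroxystyrene of hydroquinone type would compete as an O-nucleophile, could chelate ruthenium, and is air-sensitive. Ring B is built from 2,5-dihydroxybenzaldehyde, which brominates next to the formyl group and needs no aryl methyl ether cleavage.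

Assumption: the acetal carbon in 18 to 21 is a mixture of epimers and is written without configuration. It becomes the formyl carbon in step 14.

Step 1
Reactants: 1 allyl alcohol
Product: 2 allyl methoxymethyl ether
Conditions: MOMCl, iPr2NEt, CH2Cl2, 0 °C to rt; distillation
Reagents that add atoms: chloromethyl methyl ether (MOMCl), COCCl
Why: MOM protection (O-alkylation of a primary alcohol by an α-chloro ether with a hindered amine base) is routine and gives the allyl ether needed for the alkoxyallylboration.

Step 2
Reactants: 2 allyl methoxymethyl ether; 3 hexanal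
Product: 8 (3S,4S)-3-(methoxymethoxy)non-1-en-4-ol, via Z-allyllithium 4 (not isolated), via borate complex 5 (not isolated), via Z-alkoxyallylborane 6 (not isolated), via borinate adduct 7 (not isolated)
Conditions: s-BuLi, THF, −78 °C; (+)-Ipc2BOMe; BF3·OEt2; 3, −78 °C; then NaOH, H2O2, 0 °C to rt
Reagents that add atoms: none
Why: Brown asymmetric (Z)-γ-alkoxyallylboration, in which lithiation gives the internally chelated Z-allyl anion, the derived Z-borane adds to hexanal through a closed chair (Zimmerman–Traxler) transition state that turns Z geometry into the syn C1/C2 relationship, and the isopinocampheyl groups from (−)-α-pinene choose the aldehyde face that sets S at C1 and hence S at C2.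

Step 3
Reactants: 8 (3S,4S)-3-(methoxymethoxy)non-1-en-4-ol; 9 5-bromo-2-methylbenzoic acid
Product: 10 (3S,4S)-3-(methoxymethoxy)non-1-en-4-yl 5-bromo-2-methylbenzoate
Conditions: DCC, 4-(dimethylamino)pyridine (cat.), CH2Cl2, 0 °C to rt
Reagents that add atoms: none
Why: Steglich esterification acylates the only free hydroxyl (C1–OH) with retention because the C1–O bond is not broken, and the blocked C2 oxygen means the acyl group can sit only on C1.

Step 4
Reactants: 10 (3S,4S)-3-(methoxymethoxy)non-1-en-4-yl 5-bromo-2-methylbenzoate
Product: 11 (3S,4S)-3-hydroxynon-1-en-4-yl 5-bromo-2-methylbenzoate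
Conditions: ZnBr2, n-PrSH, CH2Cl2, 0 °C
Reagents that add atoms: none
Why: Lewis-acid-assisted thiolysis of the formaldehyde acetal (MOM cleavage by ZnBr2 and a soft thiol nucleophile) is fast at 0 °C and non-basic, so the hindered ortho-toluate should neither cleave nor migrate to C2–OH and both stereocentres stay untouched.

Step 5
Reactants: 12 2,5-dihydroxybenzaldehyde
Product: 13 2-bromo-3,6-dihydroxybenzaldehyde
Conditions: Br2 (1 equiv), CHCl3, 0 °C to rt
Reagents that add atoms: bromine, BrBr
Why: Electrophilic aromatic bromination is steered by the free 5-hydroxyl (the 2-hydroxyl is tied up in a hydrogen bond to the formyl group) to its ortho position next to the formyl carbon, the regiochemistry established for this very substrate.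

Step 6
Reactants: 13 2-bromo-3,6-dihydroxybenzaldehyde
Product: 14 2-bromo-3-(tert-butyldimethylsilyloxy)-6-hydroxybenzaldehyde
Conditions: TBSCl (1 equiv), imidazole, CH2Cl2, 0 °C
Reagents that add atoms: tert-butyldimethylsilyl chloride (TBSCl), CC(C)(C)[Si](C)(C)Cl
Why: Chemoselective silylation should result because the 6-hydroxyl is deactivated by its intramolecular hydrogen bond to the aldehyde, so one equivalent of TBSCl takes the more acidic, unchelated 3-hydroxyl.

Step 7
Reactants: 14 2-bromo-3-(tert-butyldimethylsilyloxy)-6-hydroxybenzaldehyde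
Product: 15 2-bromo-3-(tert-butyldimethylsilyloxy)-6-(methoxymethoxy)benzaldehyde
Conditions: MOMCl, iPr2NEt, CH2Cl2, 0 to 40 °C
Reagents that add atoms: chloromethyl methyl ether (MOMCl), COCCl
Why: MOM protection of the remaining salicyl-type phenol under amine base leaves the aryl silyl ether, bromide and aldehyde untouched and installs a group that survives hot carbonate yet falls together with the acetal in the last step.

Step 8
Reactants: 15 2-bromo-3-(tert-butyldimethylsilyloxy)-6-(methoxymethoxy)benzaldehyde
Product: 16 3-(tert-butyldimethylsilyloxy)-6-(methoxymethoxy)-2-vinylbenzaldehyde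
Conditions: Bu3SnCH=CH2, Pd(PPh3)4 (cat.), toluene, 100 °C
Reagents that add atoms: tributyl(vinyl)stannane, C=C[Sn](CCCC)(CCCC)CCCC
Why: Stille coupling under neutral, fluoride-free conditions keeps the aryl TBS ether, and the ortho formyl group speeds oxidative addition of zerovalent palladium into the crowded C–Br bond.

Step 9
Reactants: 16 3-(tert-butyldimethylsilyloxy)-6-(methoxymethoxy)-2-vinylbenzaldehyde
Product: 17 tert-butyl[3-(dimethoxymethyl)-4-(methoxymethoxy)-2-vinylphenoxy]dimethylsilane (dimethyl acetal of 16)
Conditions: MeOSiMe3, Me3SiOTf (cat.), CH2Cl2, −78 °C; Et3N quench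
Reagents that add atoms: methoxytrimethylsilane, CO[Si](C)(C)C
Why: Noyori acetalisation (alkoxysilane and catalytic silyl triflate, aprotic, −78 °C) converts even a di-ortho-substituted aldehyde, is driven by formation of the disiloxane, and is mild enough for the MOM ether, the silyl ether and the styrene.

Step 10
Reactants: 11 (3S,4S)-3-hydroxynon-1-en-4-yl 5-bromo-2-methylbenzoate; 17 dimethyl acetal of 16
Product: 18 (3S,4S)-3-{[3-(tert-butyldimethylsilyloxy)-6-(methoxymethoxy)-2-vinylphenyl](methoxy)methoxy}non-1-en-4-yl 5-bromo-2-methylbenzoate (mixed methyl acetal diene, epimers at the acetal carbon)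
Conditions: 17 (excess), pyridinium p-toluenesulfonate (cat.), toluene, 5 Å MS, 45 °C; Et3N quench, Et3N-washed silica
Reagents that add atoms: none
Why: In this acid-catalysed transacetalisation the electron-rich dimethyl acetal ionises readily, C2–OH traps the oxocarbenium ion, the sieves remove methanol, and the excess of 17 together with the crowding at the acetal carbon should stop the exchange at the mixed acetal, whose new centre forms as an inconsequential mixture of epimers.

Step 11
Reactants: 18 mixed methyl acetal diene
Product: 19 (1S)-1-[(3S)-6-(tert-butyldimethylsilyloxy)-1-methoxy-9-(methoxymethoxy)-1,3-dihydro-2-benzoxepin-3-yl]hexyl 5-bromo-2-methylbenzoate (Z-alkene in the ring, epimers at C1 of the oxepine)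
Conditions: second-generation Grubbs catalyst (H2IMes)(PCy3)Cl2Ru=CHPh (5–10 mol %), 1,4-benzoquinone (10 mol %), toluene (5 mM), 80 °C, Ar sparge
Reagents that add atoms: none
Why: The ruthenium carbene should load first on the less hindered C2 vinyl group, add to the ring B styrene in a [2+2] fashion and open the ruthenacyclobutane by cycloreversion, which forms C3=C4 and releases ethene that the argon stream removes. The closest known reaction type is ring-closing metathesis across a temporary acetal or silicon tether, and the closure of 2-vinylbenzyl allyl ethers to 1,3-dihydro-2-benzoxepines is a standard case. The single ring closed is the seven-membered oxepine (C2, O, acetal carbon, two ring B carbons, C4, C3), joined between two terminal alkenes so that both new sp2 carbons are endocyclic. No stereocentre is created, since C1 and C2 are untouched and both acetal epimers should cyclise and converge in step 14. The selectivity needed is Z geometry, which the substrate secures because a benzo-fused seven-membered ring cannot hold an E-alkene, while dilution and the short tether hold back dimerisation. The silyl ether keeps the ortho oxygen from chelating ruthenium, the aryl bromide, ester and MOM ether are inert to the catalyst, and 1,4-benzoquinone suppresses hydride-mediated migration of the allylic alkene.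

Step 12
Reactants: 19 silylated benzoxepine
Product: 20 (1S)-1-[(3S)-6-hydroxy-1-methoxy-9-(methoxymethoxy)-1,3-dihydro-2-benzoxepin-3-yl]hexyl 5-bromo-2-methylbenzoate
Conditions: Bu4NF, AcOH, THF, 0 °C
Reagents that add atoms: none
Why: Fluoride-mediated desilylation of an aryl silyl ether is very fast, and buffering with acetic acid keeps the medium from touching the ester, the acetal or the MOM ether.

Step 13
Reactants: 20 phenol bromide
Product: 21 acetal-bridged 12-membered diaryl ether lactone (C1 S, C2 S, Z-alkene, MOM ether in place)
Conditions: CuI (50 mol %), N,N-dimethylglycine, Cs2CO3, 1,4-dioxane (slow addition, final 2 mM), 100 °C, Ar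
Reagents that add atoms: none
Why: In this intramolecular ligand-accelerated Ullmann diaryl ether synthesis the caesium phenoxide binds copper, oxidative addition into the ring A C–Br bond and reductive elimination close the 12-membered ring, the Z-alkene locked in the oxepine holds the phenol close to the C1 side chain, and the ester, acetal and MOM ether tolerate dry carbonate.

Step 14
Reactants: 21 acetal-bridged macrolactone
Product: 22 CNP0238900.1 (target)
Conditions: 3 M aq. HCl, THF, rt to 40 °C
Reagents that add atoms: water, O
Why: Acid hydrolysis of both acetals (cyclic methyl acetal and MOM ether) in one operation returns the formyl group, the C2 hydroxyl and the phenol and erases the acetal epimers, while the lactone, the stereocentres and the Z-alkene should survive because ionisation at C2 is disfavoured by the neighbouring acyloxy group and the formyl-substituted ring.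

Compound list
1 | allyl alcohol | C=CCO | starting material
2 | allyl methoxymethyl ether, 3-(methoxymethoxy)prop-1-ene | C=CCOCOC | intermediate
3 | hexanal | CCCCCC=O | starting material
4 | (Z)-3-(methoxymethoxy)allyllithium | [Li]C/C=C\OCOC | intermediate
5 | lithium [(Z)-3-(methoxymethoxy)allyl](methoxy)bis(isopinocampheyl)borate, Ipc from (−)-α-pinene | [Li+].COCO/C=C\C[B-](OC)([C@H]1C[C@H]2C[C@@H]([C@@H]1C)C2(C)C)[C@H]1C[C@H]2C[C@@H]([C@@H]1C)C2(C)C | intermediate
6 | [(Z)-3-(methoxymethoxy)allyl]bis(isopinocampheyl)borane | COCO/C=C\CB([C@H]1C[C@H]2C[C@@H]([C@@H]1C)C2(C)C)[C@H]1C[C@H]2C[C@@H]([C@@H]1C)C2(C)C | intermediate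
7 | bis(isopinocampheyl)borinate of 8 | CCCCC[C@H](OB([C@H]1C[C@H]2C[C@@H]([C@@H]1C)C2(C)C)[C@H]1C[C@H]2C[C@@H]([C@@H]1C)C2(C)C)[C@@H](OCOC)C=C | intermediate
8 | (3S,4S)-3-(methoxymethoxy)non-1-en-4-ol | CCCCC[C@H](O)[C@@H](OCOC)C=C | intermediate
9 | 5-bromo-2-methylbenzoic acid | Cc1ccc(Br)cc1C(=O)O | starting material
10 | (3S,4S)-3-(methoxymethoxy)non-1-en-4-yl 5-bromo-2-methylbenzoate | CCCCC[C@H](OC(=O)c1cc(Br)ccc1C)[C@@H](OCOC)C=C | intermediate
11 | (3S,4S)-3-hydroxynon-1-en-4-yl 5-bromo-2-methylbenzoate | CCCCC[C@H](OC(=O)c1cc(Br)ccc1C)[C@@H](O)C=C | intermediate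
12 | 2,5-dihydroxybenzaldehyde | O=Cc1cc(O)ccc1O | starting material
13 | 2-bromo-3,6-dihydroxybenzaldehyde | O=Cc1c(O)ccc(O)c1Br | intermediate
14 | 2-bromo-3-(tert-butyldimethylsilyloxy)-6-hydroxybenzaldehyde | O=Cc1c(O)ccc(O[Si](C)(C)C(C)(C)C)c1Br | intermediate
15 | 2-bromo-3-(tert-butyldimethylsilyloxy)-6-(methoxymethoxy)benzaldehyde | COCOc1ccc(O[Si](C)(C)C(C)(C)C)c(Br)c1C=O | intermediate
16 | 3-(tert-butyldimethylsilyloxy)-6-(methoxymethoxy)-2-vinylbenzaldehyde | COCOc1ccc(O[Si](C)(C)C(C)(C)C)c(C=C)c1C=O | intermediate
17 | dimethyl acetal of 16 | COCOc1ccc(O[Si](C)(C)C(C)(C)C)c(C=C)c1C(OC)OC | intermediate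
18 | mixed methyl acetal diene (key-step precursor; C1 S, C2 S; acetal epimers) | CCCCC[C@H](OC(=O)c1cc(Br)ccc1C)[C@@H](OC(OC)c1c(OCOC)ccc(O[Si](C)(C)C(C)(C)C)c1C=C)C=C | intermediate
19 | silylated 1-methoxy-1,3-dihydro-2-benzoxepine (key-step product; Z-alkene; acetal epimers) | CCCCC[C@H](OC(=O)c1cc(Br)ccc1C)[C@@H]1/C=C\c2c(O[Si](C)(C)C(C)(C)C)ccc(OCOC)c2C(OC)O1 | intermediate
20 | 6-hydroxy-1-methoxy-1,3-dihydro-2-benzoxepine bromide | CCCCC[C@H](OC(=O)c1cc(Br)ccc1C)[C@@H]1/C=C\c2c(O)ccc(OCOC)c2C(OC)O1 | intermediate
21 | acetal-bridged 12-membered diaryl ether lactone | CCCCC[C@@H]1OC(=O)c2cc(ccc2C)Oc2ccc(OCOC)c3c2/C=C\[C@@H]1OC3OC | intermediate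
22 | CNP0238900.1 | CCCCC[C@@H]1OC(=O)c2cc(ccc2C)Oc2ccc(O)c(C=O)c2/C=C\[C@@H]1O | target

Total step count: 14.
Longest linear sequence: 10 steps (steps 5 to 14, from 2,5-dihydroxybenzaldehyde). The other branch runs through steps 1 to 4 and then 10 to 14, which is 9 steps.

Steps most likely to fail

First risk, step 10 (mixed acetal). The equilibrium exchange may stall at the crowded acetal carbon or run on to the symmetrical acetal. The aryl MOM ether may be lost, or the oxocarbenium ion may be intercepted by the neighbouring vinyl group. The fallback builds the acetal by oxidation instead of exchange. It sets out from 16 and 11 and comes back at 18.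
- NaBH4 in MeOH reduces 16 to the benzylic alcohol F1.
- Cl3CCN with catalytic DBU gives the benzylic trichloroacetimidate F2.
- La(OTf)3-catalysed benzylation of 11 with F2 in toluene, the reaction type used for p-methoxybenzyl ethers, gives the ring B benzyl ether F3.
- DDQ with dry MeOH and 4 Å sieves in CH2Cl2 at 0 °C removes the benzylic hydride of the electron-rich ring. Methanol then traps the oxocarbenium ion irreversibly to give 18.

Second risk, step 11 (metathesis). The carbene may load on the C2 vinyl group while the twisted, di-ortho-substituted styrene fails to engage. Intermolecular dimerisation or alkene migration would then take over. The fallback is a relay ring-closing metathesis that delivers ruthenium to the hindered carbon. It sets out from 15 (with 11) and comes back at 19.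
- Hydrostannation of commercial allyl propargyl ether (Bu3SnH, PdCl2(PPh3)2 cat., THF) gives (E)-tributyl[3-(allyloxy)prop-1-en-1-yl]stannane F4.
- Stille coupling of F4 with 15 under the conditions of step 8 gives the relay aldehyde F5.
- The conditions of step 9 give the relay dimethyl acetal F6, and exchange with 11 as in step 10 gives the relay mixed acetal F7.
- The catalyst (H2IMes)(PCy3)Cl2Ru=CHPh should now enter at the unhindered allyl ether terminus and expel 2,5-dihydrofuran. This places the carbene on C4, from where closure onto the C2 vinyl group gives 19.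

Third risk, step 13 (Ullmann macrocyclisation). Slow insertion into the unactivated C–Br bond, together with the strain of the 12-membered ring, may let oligomerisation, hydrodebromination or thermal decay win at 100 °C. The fallback inverts the polarity of ring A and closes the ring oxidatively at room temperature. It sets out from 19 and comes back at 21.
- Miyaura borylation (B2pin2, PdCl2(dppf), KOAc, dioxane, 80 °C) gives the ring A pinacol boronate F8.
- NaIO4 and NH4OAc in aqueous acetone give the silylated boronic acid F9 while the oxidation-prone phenol is still protected.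
- Bu4NF and AcOH in THF give the phenol boronic acid F10.
- Chan–Evans–Lam coupling (Cu(OAc)2, pyridine, 4 Å sieves, CH2Cl2, high dilution, rt, dry air) closes the diaryl ether to 21.

Further compounds
F1 | step 10 | [3-(tert-butyldimethylsilyloxy)-6-(methoxymethoxy)-2-vinylphenyl]methanol | COCOc1ccc(O[Si](C)(C)C(C)(C)C)c(C=C)c1CO
F2 | step 10 | 3-(tert-butyldimethylsilyloxy)-6-(methoxymethoxy)-2-vinylbenzyl 2,2,2-trichloroacetimidate | COCOc1ccc(O[Si](C)(C)C(C)(C)C)c(C=C)c1COC(=N)C(Cl)(Cl)Cl
F3 | step 10 | (3S,4S)-3-{[3-(tert-butyldimethylsilyloxy)-6-(methoxymethoxy)-2-vinylbenzyl]oxy}non-1-en-4-yl 5-bromo-2-methylbenzoate | CCCCC[C@H](OC(=O)c1cc(Br)ccc1C)[C@@H](OCc1c(OCOC)ccc(O[Si](C)(C)C(C)(C)C)c1C=C)C=C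
F4 | step 11 | (E)-tributyl[3-(allyloxy)prop-1-en-1-yl]stannane | C=CCOC/C=C/[Sn](CCCC)(CCCC)CCCC
F5 | step 11 | 2-[(E)-3-(allyloxy)prop-1-en-1-yl]-3-(tert-butyldimethylsilyloxy)-6-(methoxymethoxy)benzaldehyde | COCOc1ccc(O[Si](C)(C)C(C)(C)C)c(/C=C/COCC=C)c1C=O
F6 | step 11 | dimethyl acetal of F5 | COCOc1ccc(O[Si](C)(C)C(C)(C)C)c(/C=C/COCC=C)c1C(OC)OC
F7 | step 11 | relay mixed methyl acetal of F5 with 11 (acetal epimers) | CCCCC[C@H](OC(=O)c1cc(Br)ccc1C)[C@@H](OC(OC)c1c(OCOC)ccc(O[Si](C)(C)C(C)(C)C)c1/C=C/COCC=C)C=C
F8 | step 13 | ring A pinacol boronate of 19 | CCCCC[C@H](OC(=O)c1cc(B2OC(C)(C)C(C)(C)O2)ccc1C)[C@@H]1/C=C\c2c(O[Si](C)(C)C(C)(C)C)ccc(OCOC)c2C(OC)O1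
F9 | step 13 | ring A boronic acid, phenol still silylated | CCCCC[C@H](OC(=O)c1cc(B(O)O)ccc1C)[C@@H]1/C=C\c2c(O[Si](C)(C)C(C)(C)C)ccc(OCOC)c2C(OC)O1
F10 | step 13 | ring A boronic acid with free ring B phenol | CCCCC[C@H](OC(=O)c1cc(B(O)O)ccc1C)[C@@H]1/C=C\c2c(O)ccc(OCOC)c2C(OC)O1
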